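**Assumptions (one line):** L-proline gives the (R)-α-aminoxy ketone, and the quinine-derived primary amine gives (S)-ketone **5**. The opposite catalyst enantiomer is used if the other sense is observed.

## Retrosynthesis
1. Target **16** comes from tetrahydrochromone **14** by replacing the ring O with N–OMe (pyranone → N-alkoxypyridone).
2. **14** comes from β-diketone **12** by building the pyranone ring (acetylation/cyclodehydration). **12** comes from regioselective C-acylation of methoxy ketone **10**.
3. **10** comes from (S)-3-alkylcyclohexanone **5** by catalyst-controlled α′-aminoxylation (sets C8), N–O cleavage and O-methylation.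
4. Key bond: C5–C1′, made by enantioselective radical conjugate addition of the 5-phenylpentyl radical (from bromide **3**) to cyclohexenone **4**. This sets C5.
5. The carbocycle is pre-formed in **4**. The only rings built are the pyranone (step 7) and its conversion to the pyridone (step 8).

## Route

**Step 1**
Reactants: **1** phenylmagnesium bromide; **2** 1,5-dibromopentane (3 equiv)
Product: **3** (5-bromopentyl)benzene
Conditions: Li2CuCl4 (3 mol %), THF, 0 °C → rt
Reagents that add atoms: none
Why: Cu-catalysed Kumada-type coupling of an aryl Grignard with a primary alkyl bromide. Excess dibromide prevents double arylation, and the second C–Br survives.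

**Step 2**
Reactants: **3** (5-bromopentyl)benzene (2 equiv); **4** cyclohex-2-en-1-one
Product: **5** (S)-3-(5-phenylpentyl)cyclohexan-1-one
Conditions: 9-amino-9-deoxy-epi-quinine-derived primary amine (20 mol %), TFA (40 mol %), 4CzIPN (2 mol %), i-Pr2NEt (3 equiv), MeCN, blue LEDs, 25 °C
Reagents that add atoms: none
Why: Proposed new method: the primary amine condenses with **4** to give a chiral iminium ion. The photocatalyst oxidises i-Pr2NEt to an α-aminoalkyl radical, which abstracts Br from **3** (halogen-atom transfer) to give the primary 5-phenylpentyl radical. This nucleophilic radical adds to the β-carbon of the iminium face left open by the catalyst, setting (S)-C5. The resulting α-iminyl radical is reduced to the enamine, which is protonated and hydrolysed to the ketone. The closest known reactions are photochemical organocatalytic radical conjugate additions to cyclic enones and amine-mediated halogen-atom-transfer radical generation.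

**Step 3**
Reactants: **5**; **6** nitrosobenzene
Product: **7** (2R,5S)-2-(phenylaminooxy)-5-(5-phenylpentyl)cyclohexan-1-one
Conditions: L-proline (20 mol %), DMSO, rt, **6** (1.5 equiv) added over 4 h
Reagents that add atoms: nitrosobenzene, O=Nc1ccccc1
Why: Proline-catalysed α-aminoxylation (enamine catalysis). The enamine forms at the less hindered α′-CH2 (C6), away from the alkyl group. The nitroso oxygen is delivered syn to the proline CO2H, giving (R) at the new C–O centre (C8 of the target). Axial attack on the (S)-substrate also gives the cis-1,4 isomer, so the catalyst and substrate preferences are matched.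

**Step 4**
Reactants: **7**
Product: **8** (2R,5S)-2-hydroxy-5-(5-phenylpentyl)cyclohexan-1-one
Conditions: H2 (1 atm), 10 % Pd/C, MeOH, rt
Reagents that add atoms: none
Why: Hydrogenolysis of the weak N–O bond releases the α-hydroxy ketone and aniline. The ketone, the arene and both stereocentres are untouched.

**Step 5**
Reactants: **8**; **9** iodomethane
Product: **10** (2R,5S)-2-methoxy-5-(5-phenylpentyl)cyclohexan-1-one
Conditions: MeI (10 equiv), Ag2O (2 equiv), Et2O, rt, dark
Reagents that add atoms: iodomethane, CI
Why: Neutral Williamson-type O-methylation (Purdie conditions). No strong base is used, so the α-stereocentre is not epimerised.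

**Step 6**
Reactants: **10**; **11** methoxyacetyl chloride
Product: **12** (2R,5S)-2-methoxy-6-(2-methoxyacetyl)-5-(5-phenylpentyl)cyclohexan-1-one (enolised β-diketone; C6 not fixed)
Conditions: LDA (1.1 equiv), THF, –78 °C, 45 min; then **11** (1.2 equiv), –78 → 0 °C; NH4Cl work-up
Reagents that add atoms: methoxyacetyl chloride, COCC(=O)Cl
Why: Kinetic enolisation with LDA takes the unsubstituted CH2 (C6), not the OMe-bearing carbon. C-Acylation gives the 1,3-diketone, and this C6 becomes C4a. C5 and C2 are not epimerised.

**Step 7**
Reactants: **12**; **13** acetic anhydride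
Product: **14** (5S,8R)-3,8-dimethoxy-2-methyl-5-(5-phenylpentyl)-5,6,7,8-tetrahydro-4H-chromen-4-one
Conditions: Ac2O (5 equiv), NaOAc (3 equiv), 140 °C, 3 h; then TsOH·H2O (cat.), PhMe, 80 °C
Reagents that add atoms: acetic anhydride, CC(=O)OC(C)=O
Why: Proposed new method: Kostanecki–Robinson/Baker–Venkataraman-type chromone synthesis applied to an enolic cyclohexane-1,3-diketone. The enol acetate transfers its acetyl to the CH2(OMe) carbon to give a 1,3,5-triketone, which cyclodehydrates to the 2-methyl-3-methoxy-4-pyranone. The closest known reaction is 3-alkoxy-2-methylchromone synthesis from 2-hydroxy-ω-alkoxyacetophenones. C5 and C8 are not involved.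

**Step 8**
Reactants: **14**; **15** O-methylhydroxylamine (as HCl salt)
Product: **16** (5S,8R)-1,3,8-trimethoxy-2-methyl-5-(5-phenylpentyl)-5,6,7,8-tetrahydroquinolin-4(1H)-one (Waltherione H)
Conditions: MeONH2·HCl (5 equiv), pyridine, EtOH, 100 °C, sealed tube, 48 h
Reagents that add atoms: O-methylhydroxylamine, CON
Why: Proposed new method: the alkoxyamine adds conjugately to the vinylogous ester (C2 or C8a) and opens the pyranone. The N–H enaminone then closes onto the other electrophilic carbon and dehydrates to the N-methoxy-4-pyridone. The closest known reaction is the conversion of 3-alkoxy-2-methylpyran-4-ones to 1-hydroxy-pyridin-4-ones with hydroxylamine. The stereocentres are unchanged.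

## Compound list
1 | phenylmagnesium bromide | Br[Mg]c1ccccc1 | starting material
2 | 1,5-dibromopentane | BrCCCCCBr | starting material
3 | (5-bromopentyl)benzene | BrCCCCCc1ccccc1 | intermediate
4 | cyclohex-2-en-1-one | O=C1C=CCCC1 | starting material
5 | (S)-3-(5-phenylpentyl)cyclohexan-1-one | O=C1C[C@@H](CCCCCc2ccccc2)CCC1 | intermediate
6 | nitrosobenzene | O=Nc1ccccc1 | starting material
7 | (2R,5S)-2-(phenylaminooxy)-5-(5-phenylpentyl)cyclohexan-1-one | O=C1C[C@@H](CCCCCc2ccccc2)CC[C@H]1ONc1ccccc1 | intermediate
8 | (2R,5S)-2-hydroxy-5-(5-phenylpentyl)cyclohexan-1-one | O=C1C[C@@H](CCCCCc2ccccc2)CC[C@H]1O | intermediate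
9 | iodomethane | CI | starting material
10 | (2R,5S)-2-methoxy-5-(5-phenylpentyl)cyclohexan-1-one | O=C1C[C@@H](CCCCCc2ccccc2)CC[C@H]1OC | intermediate
11 | methoxyacetyl chloride | COCC(=O)Cl | starting material
12 | (2R,5S)-2-methoxy-6-(2-methoxyacetyl)-5-(5-phenylpentyl)cyclohexan-1-one | O=C1C(C(=O)COC)[C@@H](CCCCCc2ccccc2)CC[C@H]1OC | intermediate
13 | acetic anhydride | CC(=O)OC(C)=O | starting material
14 | (5S,8R)-3,8-dimethoxy-2-methyl-5-(5-phenylpentyl)-5,6,7,8-tetrahydro-4H-chromen-4-one | COc1c(C)oc2c(c1=O)[C@@H](CCCCCc1ccccc1)CC[C@H]2OC | intermediate
15 | O-methylhydroxylamine | CON | starting material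
16 | Waltherione H, (5S,8R)-1,3,8-trimethoxy-2-methyl-5-(5-phenylpentyl)-5,6,7,8-tetrahydroquinolin-4(1H)-one | COc1c(C)n(OC)c2c(c1=O)[C@@H](CCCCCc1ccccc1)CC[C@H]2OC | target

## Totals
- Total steps: 8.
- Longest linear sequence: 8 (1 → 3 → 5 → 7 → 8 → 10 → 12 → 14 → 16).

## Three steps most likely to fail
1. **Step 2 (enantioselective radical conjugate addition with an unactivated primary bromide).** Halogen-atom transfer from a bromide may be slow, or enantioselectivity may be low.
   Fallback: make **5** by Cu/Josiphos-catalysed asymmetric 1,4-addition of Ph(CH2)5MgBr (from **3**) to **4**, which replaces the radical step with an organometallic one.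
2. **Step 6 (regioselective C-acylation at the hindered CH2, rather than at the OMe-bearing carbon or on oxygen).**
   Fallback: install the C4a acyl group first. Do a tandem Et3B-mediated radical addition/boron-enolate aldol of the alkyl iodide and **4** with methoxyacetaldehyde, then oxidise to the diketone. Introduce the C8 oxygen afterwards by enamine aminoxylation.
3. **Step 8 (direct pyranone → N-OMe pyridone with a hindered, ring-fused pyranone).**
   Fallback: treat **14** with NH2OH·HCl to give the N-hydroxypyridone, then O-methylate with MeI/K2CO3. Alternatively, build the pyridone from the open triketone with MeONH2 instead of closing the pyranone.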